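## Retrosynthetic overview

1. Target ⇒ Heck disconnection of the triene (C8–C9) into a ring vinyl carbinol that already carries the upper amide, and the (2E,4E)-5-bromopentadienamide of the aminocyclopentenone.
2. Upper enamide ⇒ vinylic C–N coupling of a ring α-iodoenone with (2E,4E,6R)-2,4,6-trimethyldeca-2,4-dienamide.
3. α-Iodoenone ⇒ cis-4,5-diol ⇒ desymmetrizing boron-tethered oxa-Michael addition on achiral 4-hydroxy-4-vinylcyclohexa-2,5-dienone (quinone monoketal + vinyl Grignard); this organocatalytic step sets both ring stereocentres.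
4. Dienamide ⇒ two Wittig olefinations from (R)-2-methylhexanal ⇒ organocatalytic formal α-methylation of hexanal (first stereocentre of that fragment).
5. Rings: neither carbocycle is built. The cyclohexenone comes from the quinone monoketal and the cyclopentenone from the purchased aminodione; the only ring closed is the transient dioxaborolane of the key step.

Assumption: 2-amino-3-hydroxycyclopent-2-en-1-one hydrochloride is a catalogue compound, and the sense of induction of the imidazolidinone is assigned by analogy, so the mirror-image catalyst is taken if the first run shows the opposite sense. The route is written for the thiourea pseudo-enantiomer that gives the drawn diol, as checked in the first run.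

## Route

Step 1
Reactants: 1 4,4-dimethoxycyclohexa-2,5-dien-1-one; 2 vinylmagnesium bromide
Product: 4 4-ethenyl-4-hydroxycyclohexa-2,5-dien-1-one, via ketal carbinol 3 (not isolated)
Conditions: THF, −78 °C; then 1 M HCl, THF–H2O, 0 °C
Reagents that add atoms: water, O
Why: Grignard 1,2-addition to the only carbonyl of the quinone monoketal, then acid hydrolysis of the dimethyl ketal through its stabilised oxocarbenium ion, gives the achiral mirror-symmetric p-quinol with no stereocentre formed.

Step 2
Reactants: 4 4-ethenyl-4-hydroxycyclohexa-2,5-dien-1-one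
Product: 6 (4R,5S)-4-ethenyl-4,5-dihydroxycyclohex-2-en-1-one, via cyclic phenylboronate 5 (not isolated)
Conditions: PhB(OH)2 (1.2 equiv), quinidine- or quinine-derived bifunctional thiourea [N-(3,5-bis(trifluoromethyl)phenyl)-N'-(9-deoxy-epi-quinidin-9-yl or 9-deoxy-epi-quinin-9-yl)thiourea, 10 mol%, pseudo-enantiomer chosen for the configuration of 6], 4 Å MS, toluene, 0 °C; then pinacol, rt
Reagents that add atoms: phenylboronic acid, OB(O)c1ccccc1
Why: Proposed new method: phenylboronic acid esterifies the tertiary alcohol of 4 reversibly, the quinuclidine nitrogen binds boron to give a chiral tetracoordinate hydroxyboronate whose B–OH oxygen is delivered intramolecularly (5-exo) to one of the two enantiotopic β-carbons while the thiourea hydrogen-bonds the dienone carbonyl, so this desymmetrizing oxa-Michael addition sets C4 (R) and C5 (S) in one event with the cis relationship enforced by the five-membered boronate; the closest known reaction type is the amine–thiourea-catalysed boronic acid hemiester oxa-Michael addition of acyclic γ-hydroxy enones, which has not been shown on a prochiral cyclohexadienone.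

Step 3
Reactants: 6 (4R,5S)-4-ethenyl-4,5-dihydroxycyclohex-2-en-1-one
Product: 7 (4R,5S)-4-ethenyl-4,5-dihydroxy-2-iodocyclohex-2-en-1-one
Conditions: I2, pyridine, DMAP (20 mol%), CH2Cl2, 0 °C to rt
Reagents that add atoms: iodine, II
Why: Baylis–Hillman-type α-iodination of the enone (amine conjugate addition, enolate iodination, elimination) occurs at C2, the only enone α-carbon, under non-basic conditions that leave the β-hydroxy ketone and both stereocentres untouched.

Step 4
Reactants: 8 hexanal; 9 1,3-benzodithiolylium tetrafluoroborate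
Product: 11 (2R)-2-(1,3-benzodithiol-2-yl)hexan-1-ol, via benzodithiolyl aldehyde 10 (not isolated)
Conditions: (5R)-5-benzyl-2,2,3-trimethylimidazolidin-4-one·PhCO2H (20 mol%), NaH2PO4, MeCN–H2O, 0 °C; then NaBH4, MeOH, 0 °C
Reagents that add atoms: none
Why: Enamine catalysis, an SN1-type organocatalytic α-alkylation in which the imidazolidinone enamine of hexanal attacks the stabilised benzodithiolylium cation on the face remote from the benzyl group to set the (R) centre, and the aldehyde is reduced in the same flask before it can epimerise.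

Step 5
Reactants: 11 (2R)-2-(1,3-benzodithiol-2-yl)hexan-1-ol
Product: 12 (2R)-2-methylhexan-1-ol
Conditions: Raney Ni, H2 (1 atm), EtOH, rt
Reagents that add atoms: none
Why: Reductive desulfurisation cleaves all four C–S bonds and turns the benzodithiolyl carbon into the methyl group, and the stereocentre is not a reacting carbon.

Step 6
Reactants: 12 (2R)-2-methylhexan-1-ol; 13 2-(triphenylphosphoranylidene)propanal
Product: 15 (2E,4R)-2,4-dimethyloct-2-enal, via (R)-2-methylhexanal 14 (not isolated)
Conditions: TEMPO (10 mol%), PhI(OAc)2, CH2Cl2, rt; then 13, toluene, 80 °C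
Reagents that add atoms: none
Why: Oxoammonium (TEMPO) oxidation gives the α-branched aldehyde, which is trapped at once by the formyl-stabilised ylide in an E-selective Wittig olefination, so the epimerisable aldehyde is never stored.

Step 7
Reactants: 15 (2E,4R)-2,4-dimethyloct-2-enal; 16 ethyl 2-(triphenylphosphoranylidene)propanoate
Product: 17 ethyl (2E,4E,6R)-2,4,6-trimethyldeca-2,4-dienoate
Conditions: toluene, 90 °C
Reagents that add atoms: none
Why: Wittig olefination with the ester-stabilised ylide gives the (2E) trisubstituted alkene and leaves the (4E) alkene and C6 untouched.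

Step 8
Reactants: 17 ethyl (2E,4E,6R)-2,4,6-trimethyldeca-2,4-dienoate
Product: 18 (2E,4E,6R)-2,4,6-trimethyldeca-2,4-dienamide
Conditions: AlMe3, NH4Cl, toluene, 0 to 50 °C
Reagents that add atoms: ammonium chloride, [NH4+].[Cl-]
Why: Weinreb-type aluminium amide aminolysis converts the hindered ester directly into the primary amide without base that could isomerise the diene or epimerise C6.

Step 9
Reactants: 7 (4R,5S)-4-ethenyl-4,5-dihydroxy-2-iodocyclohex-2-en-1-one; 18 (2E,4E,6R)-2,4,6-trimethyldeca-2,4-dienamide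
Product: 19 (2E,4E,6R)-N-[(3R,4S)-3-ethenyl-3,4-dihydroxy-6-oxocyclohex-1-en-1-yl]-2,4,6-trimethyldeca-2,4-dienamide
Conditions: CuI (10 mol%), MeNHCH2CH2NHMe (20 mol%), Cs2CO3, THF, 50 °C
Reagents that add atoms: none
Why: Goldberg-type CuI/diamine vinylic amidation couples the activated α-iodoenone with the primary amide at C2, leaves the unactivated vinyl group alone and involves no stereocentre.

Step 10
Reactants: 20 glutaconaldehyde potassium salt
Product: 21 (2E,4E)-5-bromopenta-2,4-dienal
Conditions: Ph3PBr2, CH2Cl2, 0 °C to rt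
Reagents that add atoms: dibromotriphenylphosphorane, BrP(Br)(c1ccccc1)(c1ccccc1)c1ccccc1
Why: O-Phosphonium activation of the dienolate followed by bromide addition–elimination (vinylogous acyl substitution) gives the bromodienal, which settles as the (2E,4E) isomer.

Step 11
Reactants: 21 (2E,4E)-5-bromopenta-2,4-dienal
Product: 22 (2E,4E)-5-bromopenta-2,4-dienoic acid
Conditions: NaClO2, NaH2PO4, 2-methylbut-2-ene, t-BuOH–H2O, 0 °C to rt
Reagents that add atoms: sodium chlorite, [Na+].[O-]Cl=O
Why: Pinnick oxidation converts the aldehyde into the acid without touching the diene or the vinylic bromide.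

Step 12
Reactants: 22 (2E,4E)-5-bromopenta-2,4-dienoic acid; 23 2-amino-3-hydroxycyclopent-2-en-1-one hydrochloride
Product: 25 (2E,4E)-5-bromo-N-(2-hydroxy-5-oxocyclopent-1-en-1-yl)penta-2,4-dienamide, via acid chloride 24 (not isolated)
Conditions: (COCl)2, cat. DMF, CH2Cl2, 0 °C; then 23, Et3N, THF, 0 °C to rt
Reagents that add atoms: none
Why: Acyl chloride formation then N-acylation of the weakly nucleophilic vinylogous amide nitrogen (Schotten–Baumann-type amide formation), any O-acyl isomer rearranging to the more stable enol amide.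

Step 13
Reactants: 19 (2E,4E,6R)-N-[(3R,4S)-3-ethenyl-3,4-dihydroxy-6-oxocyclohex-1-en-1-yl]-2,4,6-trimethyldeca-2,4-dienamide; 25 (2E,4E)-5-bromo-N-(2-hydroxy-5-oxocyclopent-1-en-1-yl)penta-2,4-dienamide
Product: 26 (2E,4E,6R)-N-[(3R,4S)-3,4-dihydroxy-3-[(1E,3E,5E)-7-[(2-hydroxy-5-oxocyclopent-1-en-1-yl)amino]-7-oxohepta-1,3,5-trien-1-yl]-6-oxocyclohex-1-en-1-yl]-2,4,6-trimethyldeca-2,4-dienamide
Conditions: Pd(OAc)2 (10 mol%), Bu4NCl, NaHCO3, DMF, 45 °C, dark
Reagents that add atoms: none
Why: Heck reaction under Jeffery conditions, in which zerovalent palladium adds oxidatively to the alkenyl bromide with retention, inserts at the unhindered vinyl terminus and undergoes syn β-hydride elimination (the only β-hydrogens sit on the new carbon) to give the (E) alkene, the tertiary carbinol ruling out ketone formation.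

## Compound list

1 | 4,4-dimethoxycyclohexa-2,5-dien-1-one | COC1(OC)C=CC(=O)C=C1 | starting material
2 | vinylmagnesium bromide | C=C[Mg]Br | starting material
3 | 1-ethenyl-4,4-dimethoxycyclohexa-2,5-dien-1-ol (ketal carbinol, not isolated) | COC1(OC)C=CC(O)(C=C)C=C1 | intermediate
4 | 4-ethenyl-4-hydroxycyclohexa-2,5-dien-1-one (achiral p-quinol) | O=C1C=CC(O)(C=C)C=C1 | intermediate
5 | (3aS,7aR)-7a-ethenyl-2-phenyl-3a,7a-dihydro-1,3,2-benzodioxaborol-5(4H)-one (cis-fused cyclic phenylboronate, not isolated) | O=C1C=C[C@@]3(C=C)OB(c2ccccc2)O[C@H]3C1 | intermediate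
6 | (4R,5S)-4-ethenyl-4,5-dihydroxycyclohex-2-en-1-one (cis-diol) | O=C1C=C[C@](O)(C=C)[C@@H](O)C1 | intermediate
7 | (4R,5S)-4-ethenyl-4,5-dihydroxy-2-iodocyclohex-2-en-1-one | O=C1C(I)=C[C@](O)(C=C)[C@@H](O)C1 | intermediate
8 | hexanal | CCCCCC=O | starting material
9 | 1,3-benzodithiolylium tetrafluoroborate | F[B-](F)(F)F.C1=[S+]c2ccccc2S1 | starting material
10 | (2R)-2-(1,3-benzodithiol-2-yl)hexanal (not isolated) | CCCC[C@@H](C1Sc2ccccc2S1)C=O | intermediate
11 | (2R)-2-(1,3-benzodithiol-2-yl)hexan-1-ol | CCCC[C@@H](C1Sc2ccccc2S1)CO | intermediate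
12 | (2R)-2-methylhexan-1-ol | CCCC[C@@H](C)CO | intermediate
13 | 2-(triphenylphosphoranylidene)propanal | CC(C=O)=P(c1ccccc1)(c1ccccc1)c1ccccc1 | starting material
14 | (2R)-2-methylhexanal (not isolated) | CCCC[C@@H](C)C=O | intermediate
15 | (2E,4R)-2,4-dimethyloct-2-enal | CCCC[C@@H](C)/C=C(\C)C=O | intermediate
16 | ethyl 2-(triphenylphosphoranylidene)propanoate | CCOC(=O)C(C)=P(c1ccccc1)(c1ccccc1)c1ccccc1 | starting material
17 | ethyl (2E,4E,6R)-2,4,6-trimethyldeca-2,4-dienoate | CCCC[C@@H](C)/C=C(C)/C=C(\C)C(=O)OCC | intermediate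
18 | (2E,4E,6R)-2,4,6-trimethyldeca-2,4-dienamide | CCCC[C@@H](C)/C=C(C)/C=C(\C)C(N)=O | intermediate
19 | (2E,4E,6R)-N-[(3R,4S)-3-ethenyl-3,4-dihydroxy-6-oxocyclohex-1-en-1-yl]-2,4,6-trimethyldeca-2,4-dienamide | CCCC[C@@H](C)/C=C(C)/C=C(\C)C(=O)NC1=C[C@](O)(C=C)[C@@H](O)CC1=O | intermediate
20 | glutaconaldehyde potassium salt, potassium (1E,3E)-5-oxopenta-1,3-dien-1-olate | [K+].[O-]/C=C/C=C/C=O | starting material
21 | (2E,4E)-5-bromopenta-2,4-dienal | Br/C=C/C=C/C=O | intermediate
22 | (2E,4E)-5-bromopenta-2,4-dienoic acid | OC(=O)/C=C/C=C/Br | intermediate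
23 | 2-amino-3-hydroxycyclopent-2-en-1-one hydrochloride | NC1=C(O)CCC1=O.Cl | starting material
24 | (2E,4E)-5-bromopenta-2,4-dienoyl chloride (not isolated) | ClC(=O)/C=C/C=C/Br | intermediate
25 | (2E,4E)-5-bromo-N-(2-hydroxy-5-oxocyclopent-1-en-1-yl)penta-2,4-dienamide | O=C(/C=C/C=C/Br)NC1=C(O)CCC1=O | intermediate
26 | (2E,4E,6R)-N-[(3R,4S)-3,4-dihydroxy-3-[(1E,3E,5E)-7-[(2-hydroxy-5-oxocyclopent-1-en-1-yl)amino]-7-oxohepta-1,3,5-trien-1-yl]-6-oxocyclohex-1-en-1-yl]-2,4,6-trimethyldeca-2,4-dienamide | CCCC[C@@H](C)/C=C(C)/C=C(\C)C(=O)NC1=C[C@](O)(/C=C/C=C/C=C/C(=O)NC2=C(O)CCC2=O)[C@@H](O)CC1=O | target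

## Step count and risks

Total step count: 13. Longest linear sequence: 7 steps (hexanal 8 through steps 4, 5, 6, 7, 8, 9 and 13 to 26).

Steps most likely to fail:

Step 2 (the proposed new desymmetrization). The risks are low enantioselectivity, because the catalyst must tell apart two arms that share one carbonyl, and reversal of the oxa-Michael addition. The fallback sets out from 4 and comes back at 6, using the known chiral-phosphoric-acid acetalization/oxa-Michael desymmetrization of p-quinols. Quinol 4 and 2-methylpropanal with TRIP (10 mol%, the enantiomer that delivers F1), 4 Å MS, CH2Cl2, rt give the cis-fused dioxolane (2R,3aS,7aR)-7a-ethenyl-2-(propan-2-yl)-3a,7a-dihydro-1,3-benzodioxol-5(4H)-one F1. Acetal hydrolysis (TFA–H2O–THF, 0 °C, volatile aldehyde removed under reduced pressure) then releases 6.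

Step 9 (vinylic amidation on a free β-hydroxy ketone). The risks are carbonate-induced retro-aldol or β-elimination and copper binding by the cis-diol. The fallback sets out from 7 and comes back at 19 through a protecting-group detour that removes the free β-hydroxy ketone. 2,2-Dimethoxypropane, PPTS, acetone, rt give the acetonide (3aS,7aR)-7a-ethenyl-6-iodo-2,2-dimethyl-3a,7a-dihydro-1,3-benzodioxol-5(4H)-one F2. The same CuI/diamine/Cs2CO3 coupling with 18 gives (2E,4E,6R)-N-[(3aS,7aR)-7a-ethenyl-2,2-dimethyl-5-oxo-3a,4,5,7a-tetrahydro-1,3-benzodioxol-6-yl]-2,4,6-trimethyldeca-2,4-dienamide F3. 80% aqueous AcOH at 40 °C then unmasks 19.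

Step 13 (final Heck coupling). The risks are a sluggish reaction of the hindered tertiary vinyl carbinol and polyene isomerisation or oligomerisation. The fallback sets out from 19 and comes back at 26. Cross-metathesis of 19 with vinylboronic acid pinacol ester (second-generation Hoveyda–Grubbs catalyst, CH2Cl2, 40 °C) gives (2E,4E,6R)-N-[(3R,4S)-3,4-dihydroxy-6-oxo-3-[(E)-2-(4,4,5,5-tetramethyl-1,3,2-dioxaborolan-2-yl)ethenyl]cyclohex-1-en-1-yl]-2,4,6-trimethyldeca-2,4-dienamide F4. Suzuki–Miyaura coupling of this boronate with 25 (Pd(PPh3)4, aqueous K3PO4, THF, rt) gives 26.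

Further compounds
F1 | step 2 | (2R,3aS,7aR)-7a-ethenyl-2-(propan-2-yl)-3a,7a-dihydro-1,3-benzodioxol-5(4H)-one | O=C1C=C[C@@]3(C=C)O[C@H](C(C)C)O[C@H]3C1
F2 | step 9 | (3aS,7aR)-7a-ethenyl-6-iodo-2,2-dimethyl-3a,7a-dihydro-1,3-benzodioxol-5(4H)-one | O=C1C(I)=C[C@@]3(C=C)OC(C)(C)O[C@H]3C1
F3 | step 9 | (2E,4E,6R)-N-[(3aS,7aR)-7a-ethenyl-2,2-dimethyl-5-oxo-3a,4,5,7a-tetrahydro-1,3-benzodioxol-6-yl]-2,4,6-trimethyldeca-2,4-dienamide | CCCC[C@@H](C)/C=C(C)/C=C(\C)C(=O)NC1=C[C@@]2(C=C)OC(C)(C)O[C@H]2CC1=O
F4 | step 13 | (2E,4E,6R)-N-[(3R,4S)-3,4-dihydroxy-6-oxo-3-[(E)-2-(4,4,5,5-tetramethyl-1,3,2-dioxaborolan-2-yl)ethenyl]cyclohex-1-en-1-yl]-2,4,6-trimethyldeca-2,4-dienamide | CCCC[C@@H](C)/C=C(C)/C=C(\C)C(=O)NC1=C[C@](O)(/C=C/B2OC(C)(C)C(C)(C)O2)[C@@H](O)CC1=O
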